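**Plan**

- Feature used: ring D is bonded to indenone C3 through its C1, the carbon that lies between the two hydroxyl-bearing carbons C2 and C6, with the methyl group para at C4. C2–C3–C4(CH3)–C5 is therefore a 6-oxy-4-methyl-2-pyrone less CO2, and C1–C6(O) is an oxygen-substituted alkyne standing on C3.
- Retrosynthetic cuts, in order: the five phenol protecting groups; ring D bonds C1–C2 and C5–C6 (pyrone/alkyne cycloaddition with loss of CO2); the C3–alkyne bond (Negishi coupling at an enol triflate); the C1 carbonyl (back to CH2); the C2–ring B bond (ketone α-arylation); the ring A–O–ring B bond (SNAr).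
- Forward: rings A and B are joined first (steps 1–4) and arylated onto C2 of 7-benzyloxy-5-methoxyindan-1-one (steps 5–7). Its only carbonyl is frozen as the C3 enol triflate before the C1 methylene is oxidised (steps 8–9), so carbonyl and leaving group cannot change places. The alkynyl ether is then coupled to C3 (step 11), ring D is grown on it as the last ring (step 13), and the phenols are freed (steps 14–15).
- The alkynyl oxygen is carried as a 1-adamantyl ether: a bridgehead group can leave neither by retro-ene fragmentation (as tert-butyl would) nor by a [3,3] shift (as benzyl or allyl would) on heating, and BCl3 removes it together with the benzyl ethers.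
- Stereochemistry: the target has no stereocentre; the racemic centres that arise on the way (indanone C2, the hydroperoxide carbon, the bridgeheads of the cycloadduct) vanish in the next operation.

Key step: step 13

Assumption: 3-bromo-2-fluoro-5-methoxybenzaldehyde and 5,7-dimethoxyindan-1-one are taken as catalogue building blocks, and rotamers about the hindered aryl–indenone axes are treated as one compound.

**Route**

Step 1
Reactants: 1 methyl 2,6-dihydroxy-4-methylbenzoate
Product: 2 methyl 2-(benzyloxy)-6-hydroxy-4-methylbenzoate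
Conditions: BnBr (1.05 equiv), K2CO3, acetone, 56 °C
Reagents that add atoms: benzyl bromide, BrCc1ccccc1
Why: Williamson ether synthesis; once one oxygen is benzylated the other phenol is held in a hydrogen bond to the ester carbonyl and is far less nucleophilic, so mono-alkylation should prevail.

Step 2
Reactants: 2 methyl 2-(benzyloxy)-6-hydroxy-4-methylbenzoate; 3 3-bromo-2-fluoro-5-methoxybenzaldehyde
Product: 4 methyl 2-(benzyloxy)-6-(2-bromo-6-formyl-4-methoxyphenoxy)-4-methylbenzoate
Conditions: K2CO3, DMA, 100 °C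
Reagents that add atoms: none
Why: Nucleophilic aromatic substitution by addition–elimination; the fluorine is ortho to the formyl group that stabilises the anionic adduct, and the aryl bromide is inert without a metal catalyst.

Step 3
Reactants: 4 methyl 2-(benzyloxy)-6-(2-bromo-6-formyl-4-methoxyphenoxy)-4-methylbenzoate
Product: 6 methyl 2-(benzyloxy)-6-(2-bromo-6-hydroxy-4-methoxyphenoxy)-4-methylbenzoate, via aryl formate 5 (not isolated)
Conditions: mCPBA, CH2Cl2, 40 °C; then K2CO3 (cat.), MeOH, 23 °C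
Reagents that add atoms: 3-chloroperoxybenzoic acid (mCPBA), OOC(=O)c1cccc(Cl)c1
Why: Baeyer–Villiger (Dakin-type) oxidation in which the ortho-aryloxy-substituted aryl group should migrate in preference to hydride, followed by transesterification of the aryl formate with methanol.

Step 4
Reactants: 6 methyl 2-(benzyloxy)-6-(2-bromo-6-hydroxy-4-methoxyphenoxy)-4-methylbenzoate
Product: 7 methyl 2-(benzyloxy)-6-[2-(benzyloxy)-6-bromo-4-methoxyphenoxy]-4-methylbenzoate
Conditions: BnBr, K2CO3, DMF, 40 °C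
Reagents that add atoms: benzyl bromide, BrCc1ccccc1
Why: Williamson ether synthesis on the only free phenol of the molecule.

Step 5
Reactants: 8 5,7-dimethoxyindan-1-one
Product: 9 7-hydroxy-5-methoxyindan-1-one
Conditions: BCl3, CH2Cl2, −78 → 0 °C; then H2O
Reagents that add atoms: none
Why: Chelation-controlled Lewis-acid ether cleavage; boron bound to the ketone oxygen activates only the peri C7 methoxy group, so the C5 methyl ether (the later C6 methoxy group of the indenone) should stay.

Step 6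
Reactants: 9 7-hydroxy-5-methoxyindan-1-one
Product: 10 7-(benzyloxy)-5-methoxyindan-1-one
Conditions: BnBr, K2CO3, DMF, 60 °C
Reagents that add atoms: benzyl bromide, BrCc1ccccc1
Why: Williamson ether synthesis; the hydrogen-bonded peri phenol needs mild heating but has no competing nucleophile beside it.

Step 7
Reactants: 10 7-(benzyloxy)-5-methoxyindan-1-one; 7 methyl 2-(benzyloxy)-6-[2-(benzyloxy)-6-bromo-4-methoxyphenoxy]-4-methylbenzoate
Product: 11 methyl 2-(benzyloxy)-6-{2-(benzyloxy)-6-[7-(benzyloxy)-5-methoxy-1-oxo-2,3-dihydro-1H-inden-2-yl]-4-methoxyphenoxy}-4-methylbenzoate (racemic)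
Conditions: Pd(OAc)2 (5 mol %), XPhos (10 mol %), K3PO4, PhMe, 90 °C
Reagents that add atoms: none
Why: Palladium-catalysed α-arylation of a ketone enolate; 10 has a single enolisable position, the bulky biarylphosphine supports coupling of the ortho-aryloxy bromide, and the mild phosphate base spares the hindered benzoate.

Step 8
Reactants: 11 methyl 2-(benzyloxy)-6-{2-(benzyloxy)-6-[7-(benzyloxy)-5-methoxy-1-oxo-2,3-dihydro-1H-inden-2-yl]-4-methoxyphenoxy}-4-methylbenzoate
Product: 13 methyl 2-(benzyloxy)-6-{2-(benzyloxy)-6-[4-(benzyloxy)-6-methoxy-3-(trifluoromethanesulfonyloxy)-1H-inden-2-yl]-4-methoxyphenoxy}-4-methylbenzoate, via potassium enolate 12 (not isolated)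
Conditions: KN(SiMe3)2, THF, −78 °C; PhNTf2, −78 → 0 °C
Reagents that add atoms: N-phenylbis(trifluoromethanesulfonimide), O=S(=O)(N(c1ccccc1)S(=O)(=O)C(F)(F)F)C(F)(F)F
Why: O-sulfonylation of a ketone enolate (enol triflate formation); as 11 has one carbonyl only, the triflate can sit only on the carbon peri to the C4 benzyloxy group, which fixes the later position of the alkyne.

Step 9
Reactants: 13 methyl 2-(benzyloxy)-6-{2-(benzyloxy)-6-[4-(benzyloxy)-6-methoxy-3-(trifluoromethanesulfonyloxy)-1H-inden-2-yl]-4-methoxyphenoxy}-4-methylbenzoate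
Product: 15 methyl 2-(benzyloxy)-6-{2-(benzyloxy)-6-[4-(benzyloxy)-6-methoxy-1-oxo-3-(trifluoromethanesulfonyloxy)-1H-inden-2-yl]-4-methoxyphenoxy}-4-methylbenzoate, via C1 hydroperoxide 14 (not isolated)
Conditions: O2 (1 atm), Cs2CO3, DMSO, 23 °C
Reagents that add atoms: dioxygen, O=O
Why: Base-mediated autoxidation of a doubly activated methylene (the fluorene-to-fluorenone type), in which the indenyl anion should take up O2 at the unsubstituted C1 and the hydroperoxide collapse to the ketone by a Kornblum–DeLaMare elimination, no other C–H in the molecule being acidic enough to react.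

Step 10
Reactants: 16 adamantan-1-ol; 17 trichloroethylene
Product: 18 1-{[(E)-1,2-dichloroethenyl]oxy}adamantane
Conditions: KH, THF, 23 °C; then 17, −50 → 23 °C
Reagents that add atoms: none
Why: Addition of an alkoxide to dichloroacetylene formed in situ by dehydrochlorination of trichloroethylene, the standard entry to 1,2-dichlorovinyl ethers, the anti addition setting the E geometry.

Step 11
Reactants: 15 methyl 2-(benzyloxy)-6-{2-(benzyloxy)-6-[4-(benzyloxy)-6-methoxy-1-oxo-3-(trifluoromethanesulfonyloxy)-1H-inden-2-yl]-4-methoxyphenoxy}-4-methylbenzoate; 18 1-{[(E)-1,2-dichloroethenyl]oxy}adamantane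
Product: 21 methyl 2-(benzyloxy)-6-{2-(benzyloxy)-6-[3-[(adamantan-1-yloxy)ethynyl]-4-(benzyloxy)-6-methoxy-1-oxo-1H-inden-2-yl]-4-methoxyphenoxy}-4-methylbenzoate, via lithium alkoxyacetylide 19 (not isolated), via alkynylzinc chloride 20 (not isolated)
Conditions: 18, n-BuLi (2 equiv), THF, −78 → −40 °C; ZnCl2, −40 → 0 °C; then 15, Pd(PPh3)4 (5 mol %), THF, 23 °C
Reagents that add atoms: none
Why: Dehydrochlorination and chlorine–lithium exchange of the dichlorovinyl ether give the lithium alkoxyacetylide, and Negishi coupling of its zinc derivative with the vinylogous acyl triflate should form the C3–alkyne bond under neutral, cold conditions that the alkynyl ether tolerates.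

Step 12
Reactants: 22 3-methylglutaconic anhydride
Product: 23 6-[(tert-butyldimethylsilyl)oxy]-4-methyl-2H-pyran-2-one
Conditions: TBSCl, Et3N, CH2Cl2, 0 → 23 °C; filtered under argon and used without chromatography
Reagents that add atoms: tert-butyl(chloro)dimethylsilane, CC(C)(C)[Si](C)(C)Cl
Why: O-silylation of the enolate of a glutaconic anhydride (its 6-hydroxy-2-pyrone tautomer); the two carbonyl oxygens of the anion are equivalent by symmetry, so a single silyloxypyrone should form.

Step 13
Reactants: 21 methyl 2-(benzyloxy)-6-{2-(benzyloxy)-6-[3-[(adamantan-1-yloxy)ethynyl]-4-(benzyloxy)-6-methoxy-1-oxo-1H-inden-2-yl]-4-methoxyphenoxy}-4-methylbenzoate; 23 6-[(tert-butyldimethylsilyl)oxy]-4-methyl-2H-pyran-2-one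
Product: 25 methyl 2-(benzyloxy)-6-{2-(benzyloxy)-6-[3-{2-(adamantan-1-yloxy)-6-[(tert-butyldimethylsilyl)oxy]-4-methylphenyl}-4-(benzyloxy)-6-methoxy-1-oxo-1H-inden-2-yl]-4-methoxyphenoxy}-4-methylbenzoate, via bicyclic lactone 24 (not isolated)
Conditions: 23 (3 equiv), PhMe, 110 °C, sealed tube, argon
Reagents that add atoms: none
Why: Thermal [4+2] cycloaddition of the ketene-acetal-like diene of 23 (C3 and C6) across the triple bond of 21, concerted but asynchronous or, at the polar extreme, a vinylogous Mukaiyama–Michael addition followed by ring closure, should give the 2-oxabicyclo[2.2.2]octadienone 24, which expels CO2 in a retro-[4+2] step. The closest known reaction type is the Diels–Alder/decarboxylation sequence of 6-alkoxy- and 6-silyloxy-2-pyrones with alkynes. Ring D, the only ring formed, closes by this intermolecular two-bond annulation (ring D C1–C2 from the indenone-bound alkyne carbon to pyrone C6, ring D C5–C6 from pyrone C3 to the oxygen-bearing alkyne carbon) as a six-membered carbocycle that is aromatic as soon as CO2 has left. No lasting stereocentre is created: the two bridgehead centres of 24 are erased on aromatisation. The step needs one orientation of the two partners, and matched polarity should secure it: the nucleophilic pyrone C3, remote terminus of the silyl ketene acetal, pairs with the oxygen-bearing alkyne carbon, which is the electrophilic 1,6-acceptor position of the indenone, while the donor-substituted pyrone C6 pairs with the enolate-like alkyne carbon on C3. Chemoselectivity rests on the slim triple bond being the only unhindered acceptor (the tetrasubstituted indenone C2=C3 bond is shielded) and on the bridgehead adamantyl ether, which cannot fragment at 110 °C.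

Step 14
Reactants: 25 methyl 2-(benzyloxy)-6-{2-(benzyloxy)-6-[3-{2-(adamantan-1-yloxy)-6-[(tert-butyldimethylsilyl)oxy]-4-methylphenyl}-4-(benzyloxy)-6-methoxy-1-oxo-1H-inden-2-yl]-4-methoxyphenoxy}-4-methylbenzoate
Product: 26 methyl 2-(benzyloxy)-6-{2-(benzyloxy)-6-[3-[2-(adamantan-1-yloxy)-6-hydroxy-4-methylphenyl]-4-(benzyloxy)-6-methoxy-1-oxo-1H-inden-2-yl]-4-methoxyphenoxy}-4-methylbenzoate
Conditions: Bu4NF, AcOH, THF, 0 °C
Reagents that add atoms: none
Why: Fluoride-induced desilylation of an aryl silyl ether, buffered with acetic acid so that the phenoxide is protonated at once.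

Step 15
Reactants: 26 methyl 2-(benzyloxy)-6-{2-(benzyloxy)-6-[3-[2-(adamantan-1-yloxy)-6-hydroxy-4-methylphenyl]-4-(benzyloxy)-6-methoxy-1-oxo-1H-inden-2-yl]-4-methoxyphenoxy}-4-methylbenzoate
Product: 27 Ascomindone B, methyl 2-{2-[3-(2,6-dihydroxy-4-methylphenyl)-4-hydroxy-6-methoxy-1-oxo-1H-inden-2-yl]-6-hydroxy-4-methoxyphenoxy}-6-hydroxy-4-methylbenzoate
Conditions: BCl3, C6HMe5, CH2Cl2, −78 → −40 °C; then H2O
Reagents that add atoms: none
Why: Lewis-acid dealkylation with a cation scavenger; BCl3 should ionise the three benzyl ethers and the tertiary adamantyl ether, pentamethylbenzene and chloride take up the carbocations, and the two aryl methyl ethers (neither next to a carbonyl group) and the methyl ester should survive at low temperature.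

**Compound list**

1 | methyl 2,6-dihydroxy-4-methylbenzoate | COC(=O)c1c(O)cc(C)cc1O | starting material
2 | methyl 2-(benzyloxy)-6-hydroxy-4-methylbenzoate | COC(=O)c1c(OCc2ccccc2)cc(C)cc1O | intermediate
3 | 3-bromo-2-fluoro-5-methoxybenzaldehyde | O=Cc1cc(OC)cc(Br)c1F | starting material
4 | methyl 2-(benzyloxy)-6-(2-bromo-6-formyl-4-methoxyphenoxy)-4-methylbenzoate | COC(=O)c1c(OCc2ccccc2)cc(C)cc1Oc1c(C=O)cc(OC)cc1Br | intermediate
5 | methyl 2-(benzyloxy)-6-[2-bromo-6-(formyloxy)-4-methoxyphenoxy]-4-methylbenzoate | COC(=O)c1c(OCc2ccccc2)cc(C)cc1Oc1c(OC=O)cc(OC)cc1Br | intermediate (not isolated)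
6 | methyl 2-(benzyloxy)-6-(2-bromo-6-hydroxy-4-methoxyphenoxy)-4-methylbenzoate | COC(=O)c1c(OCc2ccccc2)cc(C)cc1Oc1c(O)cc(OC)cc1Br | intermediate
7 | methyl 2-(benzyloxy)-6-[2-(benzyloxy)-6-bromo-4-methoxyphenoxy]-4-methylbenzoate | COC(=O)c1c(OCc2ccccc2)cc(C)cc1Oc1c(OCc2ccccc2)cc(OC)cc1Br | intermediate
8 | 5,7-dimethoxyindan-1-one | COc1cc(OC)c2c(c1)CCC2=O | starting material
9 | 7-hydroxy-5-methoxyindan-1-one | COc1cc(O)c2c(c1)CCC2=O | intermediate
10 | 7-(benzyloxy)-5-methoxyindan-1-one | COc1cc(OCc3ccccc3)c2c(c1)CCC2=O | intermediate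
11 | methyl 2-(benzyloxy)-6-{2-(benzyloxy)-6-[7-(benzyloxy)-5-methoxy-1-oxo-2,3-dihydro-1H-inden-2-yl]-4-methoxyphenoxy}-4-methylbenzoate (racemic) | COC(=O)c1c(OCc2ccccc2)cc(C)cc1Oc1c(OCc2ccccc2)cc(OC)cc1C1Cc2cc(OC)cc(OCc3ccccc3)c2C1=O | intermediate
12 | potassium 2-aryl-4-(benzyloxy)-6-methoxy-1H-inden-3-olate (enolate of 11) | COC(=O)c1c(OCc2ccccc2)cc(C)cc1Oc1c(OCc2ccccc2)cc(OC)cc1C1=C([O-])c2c(OCc3ccccc3)cc(OC)cc2C1.[K+] | intermediate (not isolated)
13 | methyl 2-(benzyloxy)-6-{2-(benzyloxy)-6-[4-(benzyloxy)-6-methoxy-3-(trifluoromethanesulfonyloxy)-1H-inden-2-yl]-4-methoxyphenoxy}-4-methylbenzoate | COC(=O)c1c(OCc2ccccc2)cc(C)cc1Oc1c(OCc2ccccc2)cc(OC)cc1C1=C(OS(=O)(=O)C(F)(F)F)c2c(OCc3ccccc3)cc(OC)cc2C1 | intermediate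
14 | methyl 2-(benzyloxy)-6-{2-(benzyloxy)-6-[4-(benzyloxy)-1-hydroperoxy-6-methoxy-3-(trifluoromethanesulfonyloxy)-1H-inden-2-yl]-4-methoxyphenoxy}-4-methylbenzoate (racemic) | COC(=O)c1c(OCc2ccccc2)cc(C)cc1Oc1c(OCc2ccccc2)cc(OC)cc1C1=C(OS(=O)(=O)C(F)(F)F)c2c(OCc3ccccc3)cc(OC)cc2C1OO | intermediate (not isolated)
15 | methyl 2-(benzyloxy)-6-{2-(benzyloxy)-6-[4-(benzyloxy)-6-methoxy-1-oxo-3-(trifluoromethanesulfonyloxy)-1H-inden-2-yl]-4-methoxyphenoxy}-4-methylbenzoate | COC(=O)c1c(OCc2ccccc2)cc(C)cc1Oc1c(OCc2ccccc2)cc(OC)cc1C1=C(OS(=O)(=O)C(F)(F)F)c2c(OCc3ccccc3)cc(OC)cc2C1=O | intermediate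
16 | adamantan-1-ol | OC12CC3CC(CC(C3)C1)C2 | starting material
17 | trichloroethylene | ClC=C(Cl)Cl | starting material
18 | 1-{[(E)-1,2-dichloroethenyl]oxy}adamantane | Cl/C=C(/Cl)OC12CC3CC(CC(C3)C1)C2 | intermediate
19 | lithium (adamantan-1-yloxy)acetylide | [Li]C#COC12CC3CC(CC(C3)C1)C2 | intermediate (not isolated)
20 | [(adamantan-1-yloxy)ethynyl]zinc chloride | Cl[Zn]C#COC12CC3CC(CC(C3)C1)C2 | intermediate (not isolated)
21 | methyl 2-(benzyloxy)-6-{2-(benzyloxy)-6-[3-[(adamantan-1-yloxy)ethynyl]-4-(benzyloxy)-6-methoxy-1-oxo-1H-inden-2-yl]-4-methoxyphenoxy}-4-methylbenzoate | COC(=O)c1c(OCc2ccccc2)cc(C)cc1Oc1c(OCc2ccccc2)cc(OC)cc1C1=C(C#COC23CC4CC(CC(C4)C2)C3)c2c(OCc3ccccc3)cc(OC)cc2C1=O | intermediate (key-step precursor)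
22 | 3-methylglutaconic anhydride (4-methyl-2H-pyran-2,6(3H)-dione) | CC1=CC(=O)OC(=O)C1 | starting material
23 | 6-[(tert-butyldimethylsilyl)oxy]-4-methyl-2H-pyran-2-one | CC1=CC(=O)OC(O[Si](C)(C)C(C)(C)C)=C1 | intermediate (key-step precursor)
24 | methyl 2-(benzyloxy)-6-{2-(benzyloxy)-6-[3-{5-(adamantan-1-yloxy)-1-[(tert-butyldimethylsilyl)oxy]-8-methyl-3-oxo-2-oxabicyclo[2.2.2]octa-5,7-dien-6-yl}-4-(benzyloxy)-6-methoxy-1-oxo-1H-inden-2-yl]-4-methoxyphenoxy}-4-methylbenzoate (racemic) | COC(=O)c1c(OCc2ccccc2)cc(C)cc1Oc1c(OCc2ccccc2)cc(OC)cc1C1=C(C2=C(OC34CC5CC(CC(C5)C3)C4)C3C(C)=CC2(O[Si](C)(C)C(C)(C)C)OC3=O)c2c(OCc3ccccc3)cc(OC)cc2C1=O | intermediate (not isolated)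
25 | methyl 2-(benzyloxy)-6-{2-(benzyloxy)-6-[3-{2-(adamantan-1-yloxy)-6-[(tert-butyldimethylsilyl)oxy]-4-methylphenyl}-4-(benzyloxy)-6-methoxy-1-oxo-1H-inden-2-yl]-4-methoxyphenoxy}-4-methylbenzoate | COC(=O)c1c(OCc2ccccc2)cc(C)cc1Oc1c(OCc2ccccc2)cc(OC)cc1C1=C(c2c(OC34CC5CC(CC(C5)C3)C4)cc(C)cc2O[Si](C)(C)C(C)(C)C)c2c(OCc3ccccc3)cc(OC)cc2C1=O | intermediate (key-step product)
26 | methyl 2-(benzyloxy)-6-{2-(benzyloxy)-6-[3-[2-(adamantan-1-yloxy)-6-hydroxy-4-methylphenyl]-4-(benzyloxy)-6-methoxy-1-oxo-1H-inden-2-yl]-4-methoxyphenoxy}-4-methylbenzoate | COC(=O)c1c(OCc2ccccc2)cc(C)cc1Oc1c(OCc2ccccc2)cc(OC)cc1C1=C(c2c(OC34CC5CC(CC(C5)C3)C4)cc(C)cc2O)c2c(OCc3ccccc3)cc(OC)cc2C1=O | intermediate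
27 | Ascomindone B | COC(=O)c1c(O)cc(C)cc1Oc1c(O)cc(OC)cc1C1=C(c2c(O)cc(C)cc2O)c2c(O)cc(OC)cc2C1=O | target

**Step count**

Total: 15 steps. Longest linear sequence: 11 steps (1, 2, 3, 4, 7, 8, 9, 11, 13, 14, 15). The indanone (steps 5–6), the dichlorovinyl ether (step 10) and the pyrone (step 12) are made on side branches.

**Steps most likely to fail**

Step 13. The cycloaddition may be slow at the crowded alkyne carbon on C3, so that desilylation or self-condensation of the silyloxypyrone wins, or the orientation of the two partners may leak. The fallback sets out from 15 and brings ring D in preformed by a hindered Suzuki–Miyaura coupling. Commercial orcinol is converted with MOMCl and i-Pr2NEt into 1,3-bis(methoxymethoxy)-5-methylbenzene F1. F1 is lithiated between its two oxygens (n-BuLi, THF, 0 °C) and quenched with 2-isopropoxy-4,4,5,5-tetramethyl-1,3,2-dioxaborolane to give 2-[2,6-bis(methoxymethoxy)-4-methylphenyl]-4,4,5,5-tetramethyl-1,3,2-dioxaborolane F2. Coupling of F2 with triflate 15 (Pd(OAc)2, SPhos, K3PO4, PhMe/H2O, 90 °C) should give methyl 2-(benzyloxy)-6-{2-(benzyloxy)-6-[4-(benzyloxy)-3-[2,6-bis(methoxymethoxy)-4-methylphenyl]-6-methoxy-1-oxo-1H-inden-2-yl]-4-methoxyphenoxy}-4-methylbenzoate F3. BCl3 with pentamethylbenzene then removes the three benzyl and two methoxymethyl groups in one operation, and the route is rejoined at 27.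

Step 9. The enol triflate may be lost by attack of hydroxide or peroxide at sulfur or at C3 of the product, the delocalised anion may be oxygenated at the triflate-bearing carbon, or the anion may add to the indenone already formed. The fallback sets out from 13 and replaces C–H oxygenation by cleavage of a C=C bond. Condensation of the acidic methylene with tert-butoxybis(dimethylamino)methane (Bredereck's reagent, PhMe, 60 °C) should give the enamine methyl 2-(benzyloxy)-6-{2-(benzyloxy)-6-[4-(benzyloxy)-1-[(dimethylamino)methylidene]-6-methoxy-3-(trifluoromethanesulfonyloxy)-1H-inden-2-yl]-4-methoxyphenoxy}-4-methylbenzoate F4 (E/Z mixture). Its electron-rich exocyclic double bond is cleaved with singlet oxygen (O2, hν, tetraphenylporphyrin, CH2Cl2, −78 °C) to the ketone and DMF, and the route is rejoined at 15.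

Step 7. Oxidative addition and reductive elimination at the ortho-aryloxy bromide may be slow, so that protodebromination or aldol self-condensation of the enolate takes over. The fallback sets out from 10 and 7 and reverses the polarity of the union. Ketone 10 is α-brominated (CuBr2, EtOAc/CHCl3, reflux) to 2-bromo-7-(benzyloxy)-5-methoxyindan-1-one F5 (racemic). Bromide 7 is converted by magnesium insertion in the presence of LiCl and ZnCl2 (THF, 23 °C) into methyl 2-(benzyloxy)-6-[2-(benzyloxy)-6-(chlorozincio)-4-methoxyphenoxy]-4-methylbenzoate F6. A nickel-catalysed Negishi coupling of the α-bromo ketone with the arylzinc reagent (NiCl2(dme), 2,2'-bipyridine, THF/DME, −20 → 0 °C) should join them, and the route is rejoined at 11.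

**Further compounds**

F1 | step 13 | 1,3-bis(methoxymethoxy)-5-methylbenzene | COCOc1cc(C)cc(OCOC)c1
F2 | step 13 | 2-[2,6-bis(methoxymethoxy)-4-methylphenyl]-4,4,5,5-tetramethyl-1,3,2-dioxaborolane | COCOc1cc(C)cc(OCOC)c1B1OC(C)(C)C(C)(C)O1
F3 | step 13 | methyl 2-(benzyloxy)-6-{2-(benzyloxy)-6-[4-(benzyloxy)-3-[2,6-bis(methoxymethoxy)-4-methylphenyl]-6-methoxy-1-oxo-1H-inden-2-yl]-4-methoxyphenoxy}-4-methylbenzoate | COC(=O)c1c(OCc2ccccc2)cc(C)cc1Oc1c(OCc2ccccc2)cc(OC)cc1C1=C(c2c(OCOC)cc(C)cc2OCOC)c2c(OCc3ccccc3)cc(OC)cc2C1=O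
F4 | step 9 | methyl 2-(benzyloxy)-6-{2-(benzyloxy)-6-[4-(benzyloxy)-1-[(dimethylamino)methylidene]-6-methoxy-3-(trifluoromethanesulfonyloxy)-1H-inden-2-yl]-4-methoxyphenoxy}-4-methylbenzoate (E/Z mixture) | COC(=O)c1c(OCc2ccccc2)cc(C)cc1Oc1c(OCc2ccccc2)cc(OC)cc1C1=C(OS(=O)(=O)C(F)(F)F)c2c(OCc3ccccc3)cc(OC)cc2C1=CN(C)C
F5 | step 7 | 2-bromo-7-(benzyloxy)-5-methoxyindan-1-one (racemic) | COc1cc(OCc3ccccc3)c2c(c1)CC(Br)C2=O
F6 | step 7 | methyl 2-(benzyloxy)-6-[2-(benzyloxy)-6-(chlorozincio)-4-methoxyphenoxy]-4-methylbenzoate | COC(=O)c1c(OCc2ccccc2)cc(C)cc1Oc1c(OCc2ccccc2)cc(OC)cc1[Zn]Cl
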